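## Retrosynthetic overview

1. Feature: in ring A the unit C8(=O)–C8a=C4a–C5 is an enone whose γ-carbon is C5. With ring B (O2, C1, C8a, C4a, C4, C3) already closed, C5 travels as a methyl group on C4a. It becomes the nucleophile only at the end, against an aldehyde C6 attached to the fully substituted carbinol C7.
2. Target 28 ⇒ C6–O acylation of cis-diol 22 with silylated orsellinic acid 25. Diol 22 ⇒ C5–C6 intramolecular vinylogous aldol of the 3-acyl-4-methyl-2H-pyran 20, which closes ring A and sets C6.
3. Pyran 20 ⇒ O2–C3 conjugate hydroalkoxylation of enynone 16, so ring B is closed only once C8 is a ketone. Enynone 16 ⇒ C7–C8 aldol of the (R)-lactate dioxolanone enolate 13 with enynal 10, which sets C7.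
4. Enynal 10 ⇒ C4–C4a Sonogashira union of epoxy alkyne 4 with triflate 6. Asymmetric epoxidation of crotyl alcohol sets both oxirane centres of 4. The ester/nitrile pair of 6 distinguishes C1 from C8 and fixes the C4a=C8a geometry.
5. Ring order: oxirane (step 1), ring B (step 11), ring A (step 13).

Key step: step 13

Assumption: all locants follow the 1H-isochromene skeleton of the target (C1, O2, C3, C4, C4a, C5–C8, C8a); the monocyclic 2H-pyrans 19 and 20 are taken to rest on the closed side of their valence equilibrium with the ring-opened dienone, held by the same O2–C3=C4–C4a=C8a–C8=O push–pull array as in the target.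

## Route

Step 1
Reactants: 1 (E)-crotyl alcohol
Product: 2 (2R,3R)-2,3-epoxybutan-1-ol
Conditions: Ti(Oi-Pr)4 (cat.), D-(−)-diisopropyl tartrate (cat.), t-BuOOH, 4 Å molecular sieves, CH2Cl2, −20 °C
Reagents that add atoms: tert-butyl hydroperoxide, CC(C)(C)OO
Why: Katsuki–Sharpless asymmetric epoxidation, in which the D-(−)-tartrate complex delivers oxygen to the face of the E-allylic alcohol that gives the (2R,3R)-trans-epoxide, so that both oxirane stereocentres of the target are set here by the reagent.

Step 2
Reactants: 2 (2R,3R)-2,3-epoxybutan-1-ol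
Product: 4 (2R,3R)-2-ethynyl-3-methyloxirane, via epoxy aldehyde 3 (not isolated)
Conditions: TEMPO (cat.), PhI(OAc)2, CH2Cl2, 0 °C to rt; then MeOH, K2CO3, dimethyl (1-diazo-2-oxopropyl)phosphonate, 0 °C to rt; product kept as a distilled ethereal solution
Reagents that add atoms: dimethyl (1-diazo-2-oxopropyl)phosphonate, COP(=O)(OC)C(=[N+]=[N-])C(C)=O
Why: TEMPO (oxoammonium) oxidation and Ohira–Bestmann (Seyferth–Gilbert type) homologation are run in one flask because aldehyde 3 is volatile and water-soluble, and the oxirane centres are kept since neither C–O bond is touched and enolisation of an oxirane carbaldehyde is strongly disfavoured.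

Step 3
Reactants: 5 ethyl 2-cyano-3-oxobutanoate
Product: 6 ethyl (Z)-2-cyano-3-(trifluoromethylsulfonyloxy)but-2-enoate (triflate cis to CO2Et)
Conditions: (CF3SO2)2O, i-Pr2NEt, LiOSO2CF3, CH2Cl2, −78 to 0 °C
Reagents that add atoms: trifluoromethanesulfonic anhydride, O=S(=O)(OS(=O)(=O)C(F)(F)F)C(F)(F)F
Why: O-sulfonylation of a chelated β-dicarbonyl enolate: lithium can bridge the enolate oxygen only to the ester carbonyl, the linear nitrile being out of reach, so the triflate is placed cis to CO2Et, which puts the future C1 cis to the future alkyne and the future C8 cis to the C5 methyl.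

Step 4
Reactants: 4 (2R,3R)-2-ethynyl-3-methyloxirane; 6 ethyl (Z)-2-cyano-3-(trifluoromethylsulfonyloxy)but-2-enoate
Product: 7 ethyl (Z)-2-cyano-3-methyl-5-[(2R,3R)-3-methyloxiran-2-yl]pent-2-en-4-ynoate (alkyne cis to CO2Et)
Conditions: PdCl2(PPh3)2 (cat.), CuI (cat.), i-Pr2NEt, degassed THF, 0 °C to rt
Reagents that add atoms: none
Why: Sonogashira coupling with retention of the alkene geometry, the very electron-poor triflate adding to zerovalent palladium at or below room temperature faster than the propargylic oxirane can ionise, while a hindered tertiary amine avoids addition–elimination at C4a and the ester-cis-to-alkyne isomer is also the sterically preferred one should the alkene equilibrate.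

Step 5
Reactants: 7 ethyl (Z)-2-cyano-3-methyl-5-[(2R,3R)-3-methyloxiran-2-yl]pent-2-en-4-ynoate
Product: 9 (E)-2-(hydroxymethyl)-3-methyl-5-[(2R,3R)-3-methyloxiran-2-yl]pent-2-en-4-ynal (CH2OH cis to the alkyne), via hydroxy aldimine 8 (not isolated)
Conditions: i-Bu2AlH (3.5 equiv), CH2Cl2, −78 °C; aq. potassium sodium tartrate, then moist SiO2, 0 °C
Reagents that add atoms: water, O
Why: Twofold 1,2-reduction with i-Bu2AlH, ester to allylic alcohol (C1) and nitrile to the N-aluminated aldimine that water hydrolyses by way of 8 to the aldehyde (C8), the fully substituted β-carbon and the low temperature working against conjugate hydride delivery and oxirane opening.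

Step 6
Reactants: 9 (E)-2-(hydroxymethyl)-3-methyl-5-[(2R,3R)-3-methyloxiran-2-yl]pent-2-en-4-ynal
Product: 10 (E)-2-[(tert-butyldimethylsilyloxy)methyl]-3-methyl-5-[(2R,3R)-3-methyloxiran-2-yl]pent-2-en-4-ynal
Conditions: t-BuMe2SiCl, imidazole, CH2Cl2, 0 °C
Reagents that add atoms: tert-butyldimethylsilyl chloride, CC(C)(C)[Si](C)(C)Cl
Why: Routine silylation of the primary allylic alcohol, which keeps ring B open until C8 is a ketone, because a 2H-pyran that carries a mere carbinol at C8a would lose its push–pull stabilisation and open electrocyclically.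

Step 7
Reactants: 11 (R)-lactic acid
Product: 12 (2R,5R)-2-tert-butyl-5-methyl-1,3-dioxolan-4-one (cis)
Conditions: t-BuCHO, p-TsOH (cat.), pentane, reflux, Dean–Stark trap; crystallisation from pentane at −78 °C
Reagents that add atoms: pivalaldehyde, CC(C)(C)C=O
Why: Acid-catalysed acetalisation in the sense of self-regeneration of stereocentres: the cis-dioxolanone is the favoured isomer, is freed of the trans isomer by crystallisation, and its acetal carbon stores the stereochemical information while C7 is planarised in step 8.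

Step 8
Reactants: 12 (2R,5R)-2-tert-butyl-5-methyl-1,3-dioxolan-4-one; 10 (E)-2-[(tert-butyldimethylsilyloxy)methyl]-3-methyl-5-[(2R,3R)-3-methyloxiran-2-yl]pent-2-en-4-ynal
Product: 14 aldol adduct (2R,5S)-2-tert-butyl-5-methyl-5-[C8 carbinol side chain]-1,3-dioxolan-4-one (side chain trans to tert-butyl; both C8 epimers), via lithium enolate 13 (not isolated)
Conditions: LiN(i-Pr)2, THF, −78 °C; then 10, −78 °C; AcOH quench at −78 °C
Reagents that add atoms: none
Why: Aldol addition of the dioxolanone lithium enolate, which is attacked on the face anti to the tert-butyl group so that C8 takes the place of the former hydrogen and C7 receives the configuration of the target, the configuration of the C8 carbinol being irrelevant because it is oxidised in step 10.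

Step 9
Reactants: 14 aldol adduct
Product: 15 (2R,4E)-4-[(tert-butyldimethylsilyloxy)methyl]-2,5-dimethyl-7-[(2R,3R)-3-methyloxiran-2-yl]hept-4-en-6-yne-1,2,3-triol (both C3 epimers)
Conditions: LiBH4, THF–MeOH, 0 °C
Reagents that add atoms: none
Why: Hydride reduction of the activated acylal-type lactone, whose hemiacetal collapses with loss of pivalaldehyde (reduced as well) to bare the tertiary C7 and primary C6 hydroxyls, under conditions that leave oxirane, enyne and silyl ether alone.

Step 10
Reactants: 15 silyloxy enyne triol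
Product: 16 (2R,4E)-4-[(tert-butyldimethylsilyloxy)methyl]-1,2-dihydroxy-2,5-dimethyl-7-[(2R,3R)-3-methyloxiran-2-yl]hept-4-en-6-yn-3-one
Conditions: MnO2 (activated, excess), CH2Cl2, rt
Reagents that add atoms: none
Why: Chemoselective MnO2 oxidation, which takes only the allylic C8 carbinol and leaves the saturated primary C6 and the tertiary C7 hydroxyl.

Step 11
Reactants: 16 silyloxy enynone diol
Product: 19 (R)-2,3-dihydroxy-2-methyl-1-{4-methyl-6-[(2S,3R)-3-methyloxiran-2-yl]-2H-pyran-3-yl}propan-1-one, via free enynone triol 17 (not isolated), via methoxy dienone 18 (not isolated)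
Conditions: Bu4NF–AcOH (1:1), THF, 0 °C to rt; then MeOH, K2CO3 (cat.), 0 °C to rt
Reagents that add atoms: none
Why: Fluoride desilylation followed by a base-catalysed oxa-Michael relay of the kind used to turn hydroxy ynones into dihydropyranones: methoxide adds to C3, the δ-terminus of the C8=O/C8a=C4a/C4≡C3 acceptor, and the C1 hydroxyl replaces it at the same carbon by addition–elimination, so that only the six-membered ring B can form and the five-ring closure at C4 that converts unactivated (Z)-enynols into furans has no electrophilic carbon to use.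

Step 12
Reactants: 19 pyranyl keto diol
Product: 20 (R)-2-hydroxy-2-methyl-3-{4-methyl-6-[(2S,3R)-3-methyloxiran-2-yl]-2H-pyran-3-yl}-3-oxopropanal
Conditions: Dess–Martin periodinane, NaHCO3, CH2Cl2, 0 °C; filtered, concentrated cold and used at once
Reagents that add atoms: none
Why: Dess–Martin oxidation of the only oxidisable alcohol under buffered, essentially neutral conditions, chosen because the α-hydroxy β-keto aldehyde 20 does not tolerate base or chromatography and is carried on directly.

Step 13
Reactants: 20 (R)-2-hydroxy-2-methyl-3-{4-methyl-6-[(2S,3R)-3-methyloxiran-2-yl]-2H-pyran-3-yl}-3-oxopropanal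
Product: 22 (6R,7R)-6,7-dihydroxy-7-methyl-3-[(2S,3R)-3-methyloxiran-2-yl]-6,7-dihydro-1H-isochromen-8(5H)-one (cis-diol), via magnesium dienolate 21 (not isolated)
Conditions: Mg[N(SiMe3)2]2 (1.2 equiv), THF, −78 to −40 °C; AcOH quench at −78 °C
Reagents that add atoms: none
Why: The first amide ligand turns C7–OH into a magnesium alkoxide and the second, held beside the C4a methyl in the rotamer that places C7 syn to C5, removes a C5 proton to give the extended enolate 21 (C8a and C7 bear no hydrogen, loss of a C1 proton would create an eight-electron pyranyl anion, and the oxirane C–H cannot align with the π system). C5, the γ-terminus, then adds to the non-enolisable C6 aldehyde, an intramolecular vinylogous aldol addition of the type known for β-methyl enones that carry a tethered aldehyde; attack through C8a would give a strained cyclobutanol and reverts. Ring A closes in the allowed 6-(enolendo)-exo-trig mode through a half-chair. In that half-chair the aldehyde oxygen is pseudo-equatorial and lies close to a pseudo-axial C7–O but far from a pseudo-equatorial one, so the five-membered magnesium chelate between the C7 alkoxide and the aldehyde oxygen can form only with C7–O axial and the C7 methyl equatorial, and C5 then meets the aldehyde face that sets C6–O cis to C7–O, that is (6R) from (7R). The step needs the enolate geometry with C7 cis to C4a and needs closure to outrun the 1,2-acyl shift of the alkoxy aldehyde: the weakly basic silylamide makes enolisation reversible, so that an enolate of the wrong geometry returns to 20, while the closed product is held as a stable magnesium cis-diolate and the low temperature slows the acyl shift. Addition of the bulky amide to the neopentyl-type aldehyde should be reversible at this temperature and should not consume substrate.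

Step 14
Reactants: 23 orsellinic acid
Product: 25 2,4-bis(tert-butyldimethylsilyloxy)-6-methylbenzoic acid, via tris-silyl orsellinate 24 (not isolated)
Conditions: t-BuMe2SiCl (3.5 equiv), imidazole, DMF, rt; then AcOH–THF–H2O, rt
Reagents that add atoms: tert-butyldimethylsilyl chloride, CC(C)(C)[Si](C)(C)Cl
Why: Exhaustive silylation followed by selective solvolysis, the silyl ester being far more labile than the two aryl silyl ethers.

Step 15
Reactants: 25 2,4-bis(tert-butyldimethylsilyloxy)-6-methylbenzoic acid; 22 bicyclic cis-diol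
Product: 27 (6R,7R)-7-hydroxy-7-methyl-3-[(2S,3R)-3-methyloxiran-2-yl]-8-oxo-5,6,7,8-tetrahydro-1H-isochromen-6-yl 2,4-bis(tert-butyldimethylsilyloxy)-6-methylbenzoate, via acid chloride 26 (not isolated)
Conditions: 1-chloro-N,N,2-trimethylprop-1-en-1-amine, CH2Cl2, 0 °C; then 22, pyridine, DMAP (cat.), CH2Cl2, 0 °C to rt
Reagents that add atoms: none
Why: Acyl chloride formation under neutral conditions with the α-chloroenamine (Ghosez reagent) and DMAP-catalysed acylation, selective for the secondary C6 hydroxyl over the tertiary C7 hydroxyl on steric grounds, with retention at C6 because the C6–O bond is not broken and with a base too weak to trigger loss of the carboxylate through C5 deprotonation.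

Step 16
Reactants: 27 bis-silylated ester
Product: 28 target, (6R,7R)-7-hydroxy-7-methyl-3-[(2S,3R)-3-methyloxiran-2-yl]-8-oxo-5,6,7,8-tetrahydro-1H-isochromen-6-yl 2,4-dihydroxy-6-methylbenzoate
Conditions: Bu4NF–AcOH (1:1), THF, 0 °C
Reagents that add atoms: none
Why: Fluoride cleavage of the two aryl silyl ethers, fast at 0 °C, in a medium buffered by acetic acid so that oxirane, ester, dienol ether and the C5–H/C6–O elimination pathway are not addressed.

## Compound list

1 | (E)-crotyl alcohol | C/C=C/CO | starting material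
2 | (2R,3R)-2,3-epoxybutan-1-ol | OC[C@H]1O[C@@H]1C | intermediate
3 | (2S,3R)-3-methyloxirane-2-carbaldehyde (not isolated) | O=C[C@H]1O[C@@H]1C | intermediate
4 | (2R,3R)-2-ethynyl-3-methyloxirane | C#C[C@H]1O[C@@H]1C | intermediate
5 | ethyl 2-cyano-3-oxobutanoate | CCOC(=O)C(C#N)C(C)=O | starting material
6 | ethyl (Z)-2-cyano-3-(trifluoromethylsulfonyloxy)but-2-enoate | CCOC(=O)/C(C#N)=C(/C)OS(=O)(=O)C(F)(F)F | intermediate
7 | ethyl (Z)-2-cyano-3-methyl-5-[(2R,3R)-3-methyloxiran-2-yl]pent-2-en-4-ynoate | CCOC(=O)/C(C#N)=C(/C)C#C[C@H]1O[C@@H]1C | intermediate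
8 | 2-(iminomethyl)-3-methyl-5-[(2R,3R)-3-methyloxiran-2-yl]pent-2-en-4-yn-1-ol, CH2OH cis to alkyne (not isolated) | OC/C(C=N)=C(/C)C#C[C@H]1O[C@@H]1C | intermediate
9 | (E)-2-(hydroxymethyl)-3-methyl-5-[(2R,3R)-3-methyloxiran-2-yl]pent-2-en-4-ynal | OC/C(C=O)=C(/C)C#C[C@H]1O[C@@H]1C | intermediate
10 | (E)-2-[(tert-butyldimethylsilyloxy)methyl]-3-methyl-5-[(2R,3R)-3-methyloxiran-2-yl]pent-2-en-4-ynal | CC(C)(C)[Si](C)(C)OC/C(C=O)=C(/C)C#C[C@H]1O[C@@H]1C | intermediate
11 | (R)-lactic acid | C[C@@H](O)C(=O)O | starting material
12 | (2R,5R)-2-tert-butyl-5-methyl-1,3-dioxolan-4-one | C[C@H]1O[C@@H](C(C)(C)C)OC1=O | intermediate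
13 | lithium enolate of 12 (not isolated) | CC1=C([O-])O[C@H](C(C)(C)C)O1.[Li+] | intermediate
14 | aldol adduct, (2R,5S)-dioxolanone, C8 carbinol epimers | C[C@@]1(C(O)/C(CO[Si](C)(C)C(C)(C)C)=C(\C)C#C[C@H]2O[C@@H]2C)O[C@@H](C(C)(C)C)OC1=O | intermediate
15 | (2R,4E)-silyloxy enyne 1,2,3-triol, C3 epimers | C[C@@](O)(CO)C(O)/C(CO[Si](C)(C)C(C)(C)C)=C(\C)C#C[C@H]1O[C@@H]1C | intermediate
16 | (2R,4E)-silyloxy enynone 1,2-diol | C[C@@](O)(CO)C(=O)/C(CO[Si](C)(C)C(C)(C)C)=C(\C)C#C[C@H]1O[C@@H]1C | intermediate
17 | (2R,4E)-1,2-dihydroxy-4-(hydroxymethyl)-2,5-dimethyl-7-[(2R,3R)-3-methyloxiran-2-yl]hept-4-en-6-yn-3-one (not isolated) | C[C@@](O)(CO)C(=O)/C(CO)=C(\C)C#C[C@H]1O[C@@H]1C | intermediate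
18 | C3-methoxy dienone from 1,6-addition of methanol to 17, alkene isomers (not isolated) | C[C@@](O)(CO)C(=O)C(CO)=C(C)C=C(OC)[C@H]1O[C@@H]1C | intermediate
19 | (R)-2,3-dihydroxy-2-methyl-1-{4-methyl-6-[(2S,3R)-3-methyloxiran-2-yl]-2H-pyran-3-yl}propan-1-one | CC1=C(COC([C@H]2O[C@@H]2C)=C1)C(=O)[C@](C)(O)CO | intermediate
20 | (R)-2-hydroxy-2-methyl-3-{4-methyl-6-[(2S,3R)-3-methyloxiran-2-yl]-2H-pyran-3-yl}-3-oxopropanal | CC1=C(COC([C@H]2O[C@@H]2C)=C1)C(=O)[C@](C)(O)C=O | intermediate
21 | magnesium C7-alkoxide C8/C5-dienolate of 20, C7 cis to C4a (not isolated) | C=C1C=C([C@H]2O[C@@H]2C)OC/C1=C(\[O-])[C@](C)([O-])C=O.[Mg+2] | intermediate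
22 | (6R,7R)-6,7-dihydroxy-7-methyl-3-[(2S,3R)-3-methyloxiran-2-yl]-6,7-dihydro-1H-isochromen-8(5H)-one | O[C@@H]1CC2=C(COC([C@H]3O[C@@H]3C)=C2)C(=O)[C@]1(C)O | intermediate
23 | orsellinic acid | Cc1cc(O)cc(O)c1C(=O)O | starting material
24 | tert-butyldimethylsilyl 2,4-bis(tert-butyldimethylsilyloxy)-6-methylbenzoate (not isolated) | Cc1cc(O[Si](C)(C)C(C)(C)C)cc(O[Si](C)(C)C(C)(C)C)c1C(=O)O[Si](C)(C)C(C)(C)C | intermediate
25 | 2,4-bis(tert-butyldimethylsilyloxy)-6-methylbenzoic acid | Cc1cc(O[Si](C)(C)C(C)(C)C)cc(O[Si](C)(C)C(C)(C)C)c1C(=O)O | intermediate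
26 | 2,4-bis(tert-butyldimethylsilyloxy)-6-methylbenzoyl chloride (not isolated) | Cc1cc(O[Si](C)(C)C(C)(C)C)cc(O[Si](C)(C)C(C)(C)C)c1C(=O)Cl | intermediate
27 | bis-silylated C6 orsellinate of 22 | Cc1cc(O[Si](C)(C)C(C)(C)C)cc(O[Si](C)(C)C(C)(C)C)c1C(=O)O[C@@H]1CC2=C(COC([C@H]3O[C@@H]3C)=C2)C(=O)[C@]1(C)O | intermediate
28 | CNP0323247.1 | Cc1cc(O)cc(O)c1C(=O)O[C@@H]1CC2=C(COC([C@H]3O[C@@H]3C)=C2)C(=O)[C@]1(C)O | target

## Step count and risk

Total step count: 16.
Longest linear sequence: 13 steps (1, 2, 4, 5, 6, 8, 9, 10, 11, 12, 13, 15, 16).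

Three steps most likely to fail:

1. Step 13.
- What may go wrong: 1,2-acyl shift of the magnesium alkoxy aldehyde before enolisation; irreversible addition of the amide to the aldehyde; enolisation to the geometry that cannot reach C6; electrocyclic opening of the monocyclic pyran, whose bulky acyl group may be twisted out of conjugation.
- Fallback: the order of ring closure is inverted. Setting out from 16, Dess–Martin oxidation gives the acyclic hydroxy keto aldehyde F1. Mg[N(SiMe3)2]2 then closes ring A first, on a substrate that has no valence tautomer and whose C5 protons are acidified by the alkyne as well, to the alkynyl cyclohexenone cis-diol F2. Bu4NF–AcOH frees the C1 alcohol in the cyclohexenone triol F3. K2CO3 in MeOH closes ring B, by way of the cyclic methoxy dienone F4, onto an acceptor that ring A now holds planar. The sequence comes back to the route at 22.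

2. Step 11.
- What may go wrong: sluggish conjugate addition because the hindered ketone is twisted out of the plane of the enyne; closure at the inner alkyne carbon followed by aromatisation; loss of formaldehyde by retro-aldol cleavage at C6–C7; base-induced opening of the oxirane.
- Fallback: a stoichiometric amine relay in separate stages. Setting out from 16, Et3N·3HF gives 17, this time isolated. Pyrrolidine adds to C3 to give the push–pull dienaminone F5, which can be purified. Pyridinium p-toluenesulfonate in CH2Cl2 then exchanges the amine for the C1 hydroxyl at the same carbon. The sequence comes back to the route at 19.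

3. Step 5.
- What may go wrong: conjugate hydride delivery to the doubly activated enyne; reductive opening of the propargylic oxirane; incomplete hydrolysis of the aldimine; premature cyclisation of the hydroxy enal.
- Fallback: C1 and C8 are told apart after the reduction instead of before it. Setting out from 4 and commercial diethyl acetylmalonate, the malonate is converted with (CF3SO2)2O and i-Pr2NEt into the malonate enol triflate F6. Sonogashira coupling with 4 gives the enyne diester F7. Reduction with i-Bu2AlH, established for tetrasubstituted alkylidene malonates, gives the enyne diol F8. Monosilylation with t-BuMe2SiCl gives the mono silyl ether F9, silylated cis to the slimmer alkyne; it is separated from its isomer, which is desilylated and recycled. MnO2 oxidises the remaining allylic alcohol, and the sequence comes back to the route at 10.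

Further compounds
F1 | step 13 | (2R,4E)-4-[(tert-butyldimethylsilyloxy)methyl]-2-hydroxy-2,5-dimethyl-7-[(2R,3R)-3-methyloxiran-2-yl]-3-oxohept-4-en-6-ynal | C[C@@](O)(C=O)C(=O)/C(CO[Si](C)(C)C(C)(C)C)=C(\C)C#C[C@H]1O[C@@H]1C
F2 | step 13 | (5R,6R)-2-[(tert-butyldimethylsilyloxy)methyl]-5,6-dihydroxy-6-methyl-3-{[(2R,3R)-3-methyloxiran-2-yl]ethynyl}cyclohex-2-en-1-one | O[C@@H]1CC(C#C[C@H]2O[C@@H]2C)=C(CO[Si](C)(C)C(C)(C)C)C(=O)[C@]1(C)O
F3 | step 13 | (5R,6R)-5,6-dihydroxy-2-(hydroxymethyl)-6-methyl-3-{[(2R,3R)-3-methyloxiran-2-yl]ethynyl}cyclohex-2-en-1-one | O[C@@H]1CC(C#C[C@H]2O[C@@H]2C)=C(CO)C(=O)[C@]1(C)O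
F4 | step 13 | methanol 1,6-adduct of F3 (C3-methoxy dienone, alkene isomers) | O[C@@H]1CC(C=C(OC)[C@H]2O[C@@H]2C)=C(CO)C(=O)[C@]1(C)O
F5 | step 11 | pyrrolidine 1,6-adduct of 17 (C3-pyrrolidinyl dienone, alkene isomers) | C[C@@](O)(CO)C(=O)C(CO)=C(C)C=C(N1CCCC1)[C@H]2O[C@@H]2C
F6 | step 5 | diethyl 2-[1-(trifluoromethylsulfonyloxy)ethylidene]malonate | CCOC(=O)C(C(=O)OCC)=C(C)OS(=O)(=O)C(F)(F)F
F7 | step 5 | diethyl 2-{4-[(2R,3R)-3-methyloxiran-2-yl]but-3-yn-2-ylidene}malonate | CCOC(=O)C(C(=O)OCC)=C(C)C#C[C@H]1O[C@@H]1C
F8 | step 5 | 2-{4-[(2R,3R)-3-methyloxiran-2-yl]but-3-yn-2-ylidene}propane-1,3-diol | OCC(CO)=C(C)C#C[C@H]1O[C@@H]1C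
F9 | step 5 | mono tert-butyldimethylsilyl ether of F8, silyloxymethyl cis to the alkyne | CC(C)(C)[Si](C)(C)OC/C(CO)=C(/C)C#C[C@H]1O[C@@H]1C
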